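**Strategy.** The target is cut at the ester, at C10–C11 and at the O1–C9 bond of its oxolane ring (chain numbered C1–C19 from the pentyl end; ring = O1, C6, C7, C8, C9). The feature exploited is the 2,5-trans relation of C6 and C9 across O1 together with the oxygen on exocyclic C10. A cobalt-catalysed aerobic cyclisation of the C6 hydroxyl onto the terminal C9=C10 alkene closes the ring, sets C9 and oxygenates C10 in one operation. Its precursor is the syn-configured (4S,5S)-4-silyloxydec-1-en-5-ol, assembled by chelation-controlled allylation of (S)-2-(4-methoxybenzyloxy)heptanal. A second chelation-controlled addition then installs C10.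

Key step: step 8

**Remarks.**
- Assumption: commercial 1,2-epoxyheptane is the racemate, so step 1 resolves it while opening it.
- Design of the precursor: the C6 oxygen carries the temporary, chelating PMB group and the C7 oxygen the TBS group, which stays until the last step. At the cyclisation only the C6 hydroxyl is therefore free, and later only the C10 hydroxyl can be acylated.
- Abbreviations: PMB = 4-methoxybenzyl; TBS = tert-butyldimethylsilyl; salen = N,N'-bis(3,5-di-tert-butylsalicylidene)cyclohexane-1,2-diaminate; modp = 1-morpholinocarbamoyl-4,4-dimethylpentane-1,3-dionate; CSA = camphorsulfonic acid.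

**Route**

Step 1
Reactants: 1 rac-1,2-epoxyheptane
Product: 2 (S)-heptane-1,2-diol
Conditions: (R,R)-N,N'-bis(3,5-di-tert-butylsalicylidene)cyclohexane-1,2-diaminatocobalt acetate [(R,R)-(salen)Co(OAc), trivalent cobalt] (0.5 mol%), H2O (0.45 equiv), neat, 0 °C to rt
Reagents that add atoms: water, O
Why: Hydrolytic kinetic resolution of a terminal epoxide: the (R,R)-catalyst should hydrate the (S)-enantiomer at its terminal carbon, so the stereocentre (later C6) keeps its S configuration without a bond to it being broken and the (R)-epoxide stays behind.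

Step 2
Reactants: 2 (S)-heptane-1,2-diol
Product: 3 (4S)-2-(4-methoxyphenyl)-4-pentyl-1,3-dioxolane (both C2 epimers)
Conditions: 4-MeOC6H4CH(OMe)2, CSA (cat.), CH2Cl2, rt
Reagents that add atoms: 4-methoxybenzaldehyde dimethyl acetal, COc1ccc(C(OC)OC)cc1
Why: Acid-catalysed transacetalisation of a 1,2-diol driven by loss of methanol; the chain stereocentre is untouched and the new acetal centre is destroyed in step 3.

Step 3
Reactants: 3 (4S)-2-(4-methoxyphenyl)-4-pentyl-1,3-dioxolane
Product: 4 (S)-2-[(4-methoxybenzyl)oxy]heptan-1-ol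
Conditions: i-Bu2AlH (3 equiv), CH2Cl2, −78 to 0 °C; aq. potassium sodium tartrate
Reagents that add atoms: none
Why: Regioselective reductive acetal opening: aluminium binds the less hindered primary oxygen and hydride goes to the acetal carbon, so the PMB group should stay on the secondary oxygen and the primary alcohol is released.

Step 4
Reactants: 4 (S)-2-[(4-methoxybenzyl)oxy]heptan-1-ol
Product: 5 (S)-2-[(4-methoxybenzyl)oxy]heptanal
Conditions: Dess–Martin periodinane, NaHCO3, CH2Cl2, 0 °C to rt; used crude
Reagents that add atoms: none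
Why: Dess–Martin oxidation of a primary alcohol under buffered, non-basic conditions should give the α-alkoxy aldehyde without epimerising its α-carbon.

Step 5
Reactants: 5 (S)-2-[(4-methoxybenzyl)oxy]heptanal; 6 allyltributylstannane
Product: 7 (4S,5S)-5-[(4-methoxybenzyl)oxy]dec-1-en-4-ol
Conditions: MgBr2·OEt2 (2.5 equiv), CH2Cl2, −78 °C, then 6, −78 to −20 °C
Reagents that add atoms: none
Why: Chelation-controlled allylstannane addition (Cram chelate model): MgBr2 bridges the carbonyl and PMB-ether oxygens and allyl attacks the face opposite the pentyl group, which should set the new carbinol centre (4S, later C7) syn to the existing one.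

Step 6
Reactants: 7 (4S,5S)-5-[(4-methoxybenzyl)oxy]dec-1-en-4-ol
Product: 8 tert-butyl({(4S,5S)-5-[(4-methoxybenzyl)oxy]dec-1-en-4-yl}oxy)dimethylsilane
Conditions: TBSOTf, 2,6-lutidine, CH2Cl2, −78 to 0 °C
Reagents that add atoms: tert-butyldimethylsilyl trifluoromethanesulfonate, CC(C)(C)[Si](C)(C)OS(=O)(=O)C(F)(F)F
Why: Silyl ether formation with a silyl triflate and a hindered base is reliable for a hindered secondary alcohol and leaves the PMB ether, the alkene and both stereocentres untouched.

Step 7
Reactants: 8 tert-butyl({(4S,5S)-5-[(4-methoxybenzyl)oxy]dec-1-en-4-yl}oxy)dimethylsilane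
Product: 9 (4S,5S)-4-[(tert-butyldimethylsilyl)oxy]dec-1-en-5-ol
Conditions: DDQ, CH2Cl2/pH 7 phosphate buffer (10:1), 0 °C to rt
Reagents that add atoms: none
Why: Oxidative PMB-ether cleavage (benzylic hydride abstraction by DDQ, then hydrolysis of the oxocarbenium ion) is selective over the TBS ether and the unactivated terminal alkene, and the neutral buffer should prevent 1,2-silyl migration.

Step 8
Reactants: 9 (4S,5S)-4-[(tert-butyldimethylsilyl)oxy]dec-1-en-5-ol
Product: 10 [(2R,4S,5S)-4-[(tert-butyldimethylsilyl)oxy]-5-pentyltetrahydrofuran-2-yl]methanol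
Conditions: bis(1-morpholinocarbamoyl-4,4-dimethylpentane-1,3-dionato)cobalt [Co(modp)2, divalent cobalt] (10 mol%), t-BuOOH (10 mol%), O2 (1 atm), 4 Å MS, i-PrOH, 55 °C
Reagents that add atoms: dioxygen, O=O
Why: Divalent cobalt in Co(modp)2 is oxidised by O2 and t-BuOOH to a trivalent cobalt species that binds the free C6 hydroxyl as its alkoxide, the oxygen adds to the internal alkene carbon C9, and the C10 radical so formed is captured by O2 and reduced to the primary alcohol with i-PrOH as terminal reductant. The closest known reaction type is the Mukaiyama aerobic oxidative cyclisation of 1-substituted pent-4-en-1-ols to trans-2,5-disubstituted tetrahydrofuran-2-ylmethanols. The single ring (O1, C6, C7, C8, C9) closes in the 5-exo-trig mode through the O1–C9 bond. The new stereocentre C9 (R) is controlled by the C6 stereocentre: in the chair-like, cobalt-bound transition state the pentyl group sits pseudo-equatorial and the alkene folds so that C10 ends up trans to it across O1. The step needs 2,5-trans over 2,5-cis selectivity and hydroxylative rather than reductive termination; the C6 pentyl group is expected to override the C7 silyloxy group, which must sit pseudo-axial (2,4-trans to C10) against the weaker 2,4-cis preference of such closures, and O2 saturation in i-PrOH favours the alcohol. Only the C6 hydroxyl can close a ring, since the C7 oxygen is silylated and would in any case have to form a four-membered ring.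

Step 9
Reactants: 10 [(2R,4S,5S)-4-[(tert-butyldimethylsilyl)oxy]-5-pentyltetrahydrofuran-2-yl]methanol
Product: 11 (2R,4S,5S)-4-[(tert-butyldimethylsilyl)oxy]-5-pentyltetrahydrofuran-2-carbaldehyde
Conditions: Dess–Martin periodinane, NaHCO3, CH2Cl2, 0 °C to rt; used crude
Reagents that add atoms: none
Why: Buffered Dess–Martin oxidation of the primary alcohol, with immediate use of the crude aldehyde, should keep the α-centre C9 from epimerising.

Step 10
Reactants: 11 (2R,4S,5S)-4-[(tert-butyldimethylsilyl)oxy]-5-pentyltetrahydrofuran-2-carbaldehyde; 12 9-bromonon-1-ene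
Product: 14 (1R)-1-[(2R,4S,5S)-4-[(tert-butyldimethylsilyl)oxy]-5-pentyltetrahydrofuran-2-yl]dec-9-en-1-ol, via non-8-enylmagnesium bromide 13 (not isolated)
Conditions: 12, Mg, Et2O, reflux; then 11 precomplexed with MgBr2·OEt2, CH2Cl2, −78 °C
Reagents that add atoms: none
Why: Chelation-controlled Grignard addition (Cram chelate model): magnesium held between ring oxygen O1 and the carbonyl oxygen exposes the face flanked by the C9 hydrogen, so the nonenyl group should add to give the threo, (R)-configured carbinol C10.

Step 11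
Reactants: 14 (1R)-1-[(2R,4S,5S)-4-[(tert-butyldimethylsilyl)oxy]-5-pentyltetrahydrofuran-2-yl]dec-9-en-1-ol; 15 dodecanoyl chloride
Product: 16 (1R)-1-[(2R,4S,5S)-4-[(tert-butyldimethylsilyl)oxy]-5-pentyltetrahydrofuran-2-yl]dec-9-en-1-yl dodecanoate
Conditions: pyridine, DMAP (cat.), CH2Cl2, 0 °C to rt
Reagents that add atoms: none
Why: DMAP-catalysed acylation with an acid chloride (nucleophilic catalysis through the acylpyridinium ion) esterifies the only free hydroxyl with retention at C10.

Step 12
Reactants: 16 (1R)-1-[(2R,4S,5S)-4-[(tert-butyldimethylsilyl)oxy]-5-pentyltetrahydrofuran-2-yl]dec-9-en-1-yl dodecanoate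
Product: 17 (1R)-1-[(2R,4S,5S)-4-hydroxy-5-pentyltetrahydrofuran-2-yl]dec-9-en-1-yl dodecanoate
Conditions: HF·pyridine, pyridine, THF, 0 °C to rt
Reagents that add atoms: none
Why: Fluoride-mediated desilylation under buffered, mildly acidic conditions should free the C7 hydroxyl without touching the ester, the alkene or any stereocentre; acyl migration is disfavoured because the C7 and C10 oxygens lie on opposite faces of the ring.

**Compound list**

1 | rac-1,2-epoxyheptane (2-pentyloxirane) | CCCCCC1CO1 | starting material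
2 | (S)-heptane-1,2-diol | CCCCC[C@H](O)CO | intermediate
3 | (4S)-2-(4-methoxyphenyl)-4-pentyl-1,3-dioxolane (both C2 epimers) | CCCCC[C@H]1COC(c2ccc(OC)cc2)O1 | intermediate
4 | (S)-2-[(4-methoxybenzyl)oxy]heptan-1-ol | CCCCC[C@H](OCc1ccc(OC)cc1)CO | intermediate
5 | (S)-2-[(4-methoxybenzyl)oxy]heptanal | CCCCC[C@H](OCc1ccc(OC)cc1)C=O | intermediate
6 | allyltributylstannane | C=CC[Sn](CCCC)(CCCC)CCCC | starting material
7 | (4S,5S)-5-[(4-methoxybenzyl)oxy]dec-1-en-4-ol | C=CC[C@H](O)[C@H](CCCCC)OCc1ccc(OC)cc1 | intermediate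
8 | tert-butyl({(4S,5S)-5-[(4-methoxybenzyl)oxy]dec-1-en-4-yl}oxy)dimethylsilane | C=CC[C@H](O[Si](C)(C)C(C)(C)C)[C@H](CCCCC)OCc1ccc(OC)cc1 | intermediate
9 | (4S,5S)-4-[(tert-butyldimethylsilyl)oxy]dec-1-en-5-ol | C=CC[C@H](O[Si](C)(C)C(C)(C)C)[C@H](CCCCC)O | intermediate
10 | [(2R,4S,5S)-4-[(tert-butyldimethylsilyl)oxy]-5-pentyltetrahydrofuran-2-yl]methanol | OC[C@H]1C[C@H](O[Si](C)(C)C(C)(C)C)[C@H](CCCCC)O1 | intermediate
11 | (2R,4S,5S)-4-[(tert-butyldimethylsilyl)oxy]-5-pentyltetrahydrofuran-2-carbaldehyde | O=C[C@H]1C[C@H](O[Si](C)(C)C(C)(C)C)[C@H](CCCCC)O1 | intermediate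
12 | 9-bromonon-1-ene | C=CCCCCCCCBr | starting material
13 | non-8-enylmagnesium bromide | C=CCCCCCCC[Mg]Br | intermediate
14 | (1R)-1-[(2R,4S,5S)-4-[(tert-butyldimethylsilyl)oxy]-5-pentyltetrahydrofuran-2-yl]dec-9-en-1-ol | C=CCCCCCCC[C@@H](O)[C@H]1C[C@H](O[Si](C)(C)C(C)(C)C)[C@H](CCCCC)O1 | intermediate
15 | dodecanoyl chloride | CCCCCCCCCCCC(=O)Cl | starting material
16 | (1R)-1-[(2R,4S,5S)-4-[(tert-butyldimethylsilyl)oxy]-5-pentyltetrahydrofuran-2-yl]dec-9-en-1-yl dodecanoate | C=CCCCCCCC[C@@H](OC(=O)CCCCCCCCCCC)[C@H]1C[C@H](O[Si](C)(C)C(C)(C)C)[C@H](CCCCC)O1 | intermediate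
17 | (1R)-1-[(2R,4S,5S)-4-hydroxy-5-pentyltetrahydrofuran-2-yl]dec-9-en-1-yl dodecanoate (CNP0219213.1) | C=CCCCCCCC[C@@H](OC(=O)CCCCCCCCCCC)[C@H]1C[C@H](O)[C@H](CCCCC)O1 | target

**Totals.** Total step count: 12. Longest linear sequence: 12 steps (1 to 17); the Grignard reagent 13 is made in the flask within step 10.

**Steps most likely to fail**

Step 8 (key step). Trans selectivity may erode because the C7 silyloxy group, forced pseudo-axial, works against the C6 pentyl group. Reductive termination at C10, over-oxidation of C10 and silyl migration from the C7 to the C6 oxygen in warm i-PrOH would lower the return further. The fallback sets out from 8 and comes back at 10; it sets C9 by catalyst-controlled resolution and SN2 inversion instead of by the ring substituents. Epoxidation of 8 with mCPBA (NaHCO3, CH2Cl2) should give tert-butyl({(2S,3S)-3-[(4-methoxybenzyl)oxy]-1-(oxiran-2-yl)octan-2-yl}oxy)dimethylsilane F1 as a mixture of oxirane epimers. Hydrolytic kinetic resolution with (S,S)-(salen)Co(OAc) (trivalent cobalt) and H2O (0.55 equiv) should hydrolyse the (R)-oxirane epimer to (2R,4S,5S)-4-[(tert-butyldimethylsilyl)oxy]-5-[(4-methoxybenzyl)oxy]decane-1,2-diol F3. It should leave tert-butyl({(2S,3S)-3-[(4-methoxybenzyl)oxy]-1-[(2S)-oxiran-2-yl]octan-2-yl}oxy)dimethylsilane F2. DDQ in buffered wet CH2Cl2 then removes the PMB group to give (2S,3S)-2-[(tert-butyldimethylsilyl)oxy]-1-[(2S)-oxiran-2-yl]octan-3-ol F4. Catalytic CSA in CH2Cl2 lets the C6 hydroxyl open the oxirane at C9 in the 5-exo mode with inversion, which gives 10.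

Step 10. Facial selectivity may be poor if the O1–Mg–O=C chelate is not maintained and Felkin–Anh addition competes, and the basic reagent may epimerise the aldehyde at C9. The fallback sets out from 11 and comes back at 14; it sets C10 by hydride delivery instead of by carbon addition. Addition of 13 to 11 in THF at −78 °C without regard to selectivity gives 1-[(2R,4S,5S)-4-[(tert-butyldimethylsilyl)oxy]-5-pentyltetrahydrofuran-2-yl]dec-9-en-1-ol (both C1 epimers) F5. Dess–Martin oxidation gives 1-[(2R,4S,5S)-4-[(tert-butyldimethylsilyl)oxy]-5-pentyltetrahydrofuran-2-yl]dec-9-en-1-one F6. Reduction with LiBH(s-Bu)3 in THF at −78 °C under Felkin–Anh control (hydride anti to the C9–O1 bond) should give the threo alcohol 14.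

Step 5. Syn selectivity may erode if MgBr2 fails to hold the PMB oxygen and the carbonyl in a chelate or cleaves the PMB ether, and 5 may epimerise at its α-carbon during handling. The fallback sets out from 5 and comes back at 7; it replaces chelate control by reagent control. Brown allylation with (−)-Ipc2B(allyl) (from (+)-α-pinene) in Et2O at −78 °C, followed by NaOH/H2O2 work-up, should deliver allyl to the Si face of the aldehyde and give the (4S) carbinol 7 directly. This path makes no further compound (F0).

**Further compounds**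

F0 | step 5 | none | none
F1 | step 8 | tert-butyl({(2S,3S)-3-[(4-methoxybenzyl)oxy]-1-(oxiran-2-yl)octan-2-yl}oxy)dimethylsilane (both oxirane epimers) | CCCCC[C@H](OCc1ccc(OC)cc1)[C@@H](O[Si](C)(C)C(C)(C)C)CC1CO1
F2 | step 8 | tert-butyl({(2S,3S)-3-[(4-methoxybenzyl)oxy]-1-[(2S)-oxiran-2-yl]octan-2-yl}oxy)dimethylsilane | CCCCC[C@H](OCc1ccc(OC)cc1)[C@@H](O[Si](C)(C)C(C)(C)C)C[C@H]1CO1
F3 | step 8 | (2R,4S,5S)-4-[(tert-butyldimethylsilyl)oxy]-5-[(4-methoxybenzyl)oxy]decane-1,2-diol | CCCCC[C@H](OCc1ccc(OC)cc1)[C@@H](O[Si](C)(C)C(C)(C)C)C[C@@H](O)CO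
F4 | step 8 | (2S,3S)-2-[(tert-butyldimethylsilyl)oxy]-1-[(2S)-oxiran-2-yl]octan-3-ol | CCCCC[C@H](O)[C@@H](O[Si](C)(C)C(C)(C)C)C[C@H]1CO1
F5 | step 10 | 1-[(2R,4S,5S)-4-[(tert-butyldimethylsilyl)oxy]-5-pentyltetrahydrofuran-2-yl]dec-9-en-1-ol (both C1 epimers) | C=CCCCCCCCC(O)[C@H]1C[C@H](O[Si](C)(C)C(C)(C)C)[C@H](CCCCC)O1
F6 | step 10 | 1-[(2R,4S,5S)-4-[(tert-butyldimethylsilyl)oxy]-5-pentyltetrahydrofuran-2-yl]dec-9-en-1-one | C=CCCCCCCCC(=O)[C@H]1C[C@H](O[Si](C)(C)C(C)(C)C)[C@H](CCCCC)O1
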